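**Retrosynthetic overview**
- The target is reached from its C3 epimer by Mitsunobu inversion; the C8 benzoate is put on the ten-membered hydroxy acetate just before.
- The only ring is closed once, at C6–C7: SmI2 turns an acyclic (2Z,6Z)-farnesane bromoketone enal into a samarium enolate that adds to the enal carbon. This is the C1–C10 bond by which farnesyl precursors are cyclised to germacradienes. An Evans–Tishchenko reduction in the same flask sets C8 and places the acetate on O6.
- The bromoketone enal comes from a bis-silyl ester: ester to isobutenyl ketone, 1,4-hydrosilylation and bromination, then oxidation of the primary silyl ether.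
- The C3 carbinol and its Z-olefin come from an asymmetric Nozaki–Hiyama–Kishi coupling of a Z-iodobutenyl silyl ether with a Z-aldehyde ester.
- Both Z-olefins are set by ring templates: Birch reduction and selective ozonolysis of 3-methylanisole, and hydroalumination–iodination of but-2-yn-1-ol.

Assumption: ring compounds carry germacrane numbering (ring C1 to C10, double bonds C1=C10 and C4=C5, isopropyl on C7, oxygen on C3, C6 and C8), and in step 5 the ligand antipode that gives the 6S carbinol is used (both antipodes are made from D- or L-valinol).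

**Step 1**
Reactants: 1 but-2-yn-1-ol
Product: 3 (2Z)-3-iodobut-2-en-1-ol, via cyclic alkenylalanate 2 (not isolated)
Conditions: NaAlH2(OCH2CH2OCH3)2, Et2O, 0 °C to rt; EtOAc; then I2, THF, −78 to 0 °C
Reagents that add atoms: iodine, II (NaAlH2(OCH2CH2OCH3)2, [Na+].[AlH2-](OCCOC)OCCOC, puts Al, Na and alkoxide into 2 only)
Why: Hydroxyl-directed trans-hydroalumination of the propargylic alcohol puts aluminium on C3 cis to the CH2O arm in a five-membered alanate, and iodinolysis with retention gives the Z iodide (hydroalumination–iodination).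

**Step 2**
Reactants: 3 (2Z)-3-iodobut-2-en-1-ol
Product: 4 triethyl{[(2Z)-3-iodobut-2-en-1-yl]oxy}silane
Conditions: Et3SiCl, imidazole, CH2Cl2, 0 °C
Reagents that add atoms: chlorotriethylsilane, CC[Si](Cl)(CC)CC
Why: Imidazole-promoted silylation of a primary alcohol (silyl ether formation).

**Step 3**
Reactants: 5 3-methylanisole
Product: 6 1-methoxy-5-methylcyclohexa-1,4-diene
Conditions: Li, liquid NH3, THF, t-BuOH, −78 to −33 °C; NH4Cl
Reagents that add atoms: none
Why: Birch reduction of an anisole gives the 1,4-diene with the methoxy and methyl groups on the two double bonds.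

**Step 4**
Reactants: 6 1-methoxy-5-methylcyclohexa-1,4-diene
Product: 8 methyl (3Z)-3-methyl-6-oxohex-3-enoate, via methoxy hydroperoxide 7 (not isolated)
Conditions: O3 (1.0 equiv), CH2Cl2–MeOH 4:1, NaHCO3, −78 °C; then Me2S, −78 °C to rt; used crude
Reagents that add atoms: ozone, [O-][O+]=O (methanol, CO, enters 7 only)
Why: Ozone cleaves the electron-rich enol ether double bond much faster than the trisubstituted alkene, and the ring has already fixed the remaining olefin as Z (selective ozonolysis with reductive work-up).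

**Step 5**
Reactants: 8 methyl (3Z)-3-methyl-6-oxohex-3-enoate; 4 triethyl{[(2Z)-3-iodobut-2-en-1-yl]oxy}silane
Product: 9 methyl (3Z,6S,7Z)-3,7-dimethyl-6,9-bis(triethylsilyloxy)nona-3,7-dienoate
Conditions: CrCl2 (10 mol%), valinol-derived oxazolinyl-aryl methanesulfonamide ligand (11 mol%), proton sponge (11 mol%), NiCl2·(2,9-dimethyl-1,10-phenanthroline) (2 mol%), Mn powder, LiCl, Et3SiCl, MeCN, rt
Reagents that add atoms: chlorotriethylsilane, CC[Si](Cl)(CC)CC
Why: Catalytic asymmetric Nozaki–Hiyama–Kishi coupling, in which the alkenylchromium adds only to the aldehyde with retention of olefin geometry, the chiral sulfonamide ligand on chromium sets C6 of 9 as S (later ring C3), and Et3SiCl releases the chromium alkoxide as its silyl ether so that Mn can turn the metal over.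

**Step 6**
Reactants: 9 methyl (3Z,6S,7Z)-3,7-dimethyl-6,9-bis(triethylsilyloxy)nona-3,7-dienoate
Product: 11 (6Z,9S,10Z)-2,6,10-trimethyl-9,12-bis(triethylsilyloxy)dodeca-2,6,10-trien-4-one, via Weinreb amide 10 (not isolated)
Conditions: MeNH(OMe)·HCl (1.5 equiv), i-PrMgCl (3 equiv), THF, −20 °C; then 2-methylprop-1-enylmagnesium bromide, −20 to 0 °C; aq. NH4Cl
Reagents that add atoms: 2-methylprop-1-enylmagnesium bromide, CC(C)=C[Mg]Br (N,O-dimethylhydroxylamine hydrochloride, CNOC.Cl, enters 10 only)
Why: The magnesium amide converts the ester into the Weinreb amide in the flask, and Grignard addition stops at the ketone because the chelated tetrahedral adduct survives until work-up (Weinreb ketone synthesis).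

**Step 7**
Reactants: 11 (6Z,9S,10Z)-2,6,10-trimethyl-9,12-bis(triethylsilyloxy)dodeca-2,6,10-trien-4-one
Product: 13 (6Z,9S,10Z)-3-bromo-2,6,10-trimethyl-9,12-bis(triethylsilyloxy)dodeca-6,10-dien-4-one (both C3 epimers), via triethylsilyl enol ether 12 (not isolated)
Conditions: Et3SiH (1.05 equiv), RhCl(PPh3)3 (1 mol%), THF, 50 °C; then NBS (1.0 equiv), THF, −78 °C
Reagents that add atoms: N-bromosuccinimide, O=C1CCC(=O)N1Br (triethylsilane, CC[SiH](CC)CC, puts Si into 12 only)
Why: Rhodium-catalysed 1,4-hydrosilylation of the s-cis β,β-disubstituted enone forms the enol silane only toward C3 of 11 (later ring C7), and bromination of that enol silane is far faster than attack on the isolated alkenes, so bromine goes on regiospecifically.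

**Step 8**
Reactants: 13 (6Z,9S,10Z)-3-bromo-2,6,10-trimethyl-9,12-bis(triethylsilyloxy)dodeca-6,10-dien-4-one
Product: 14 (2Z,4S,6Z)-10-bromo-3,7,11-trimethyl-9-oxo-4-(triethylsilyloxy)dodeca-2,6-dienal
Conditions: (COCl)2, DMSO, CH2Cl2, −78 to −35 °C; then Et3N, −78 to −20 °C
Reagents that add atoms: none
Why: Under Swern conditions the chlorosulfonium reagent cleaves a primary triethylsilyl ether and oxidises it directly to the aldehyde, while the secondary silyl ether survives at low temperature (oxidative desilylation).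

**Step 9**
Reactants: 14 (2Z,4S,6Z)-10-bromo-3,7,11-trimethyl-9-oxo-4-(triethylsilyloxy)dodeca-2,6-dienal
Product: 16 (1(10)Z,3S,4Z,6S,7R,8S)-6-acetoxy-3-(triethylsilyloxy)germacra-1(10),4-dien-8-ol, via samarium aldolate 15 (not isolated)
Conditions: SmI2 (2.1 equiv, 0.1 M in THF, syringe pump) into 14 (2 mM in THF), −78 °C; then MeCHO (10 equiv), −78 to −10 °C; aq. NaHCO3
Reagents that add atoms: acetaldehyde, CC=O (SmI2, I[Sm]I, puts Sm and I into 15 only)
Why: Proposed new method: SmI2 cleaves only the C–Br bond and so gives a regiodefined Z-configured trivalent samarium enolate (the more acidic C9–H2 is never deprotonated) that adds to the tethered enal through a samarium-bridged chair in which the tether holds C5 axial and the isopropyl group outside the forming ring (anti aldol) and on the enal face that carries C2 and lies opposite OSiEt3 (C3–H eclipsed with the olefin by allylic 1,3-strain, so 3S gives 6S and 7R), after which the samarium hemiacetal of acetaldehyde delivers hydride intramolecularly to C8 (8S) and leaves the acetate on O6; the closest known reactions are the SmI2 Reformatsky medium-ring closure and the Evans–Tishchenko reduction.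

**Step 10**
Reactants: 16 (1(10)Z,3S,4Z,6S,7R,8S)-6-acetoxy-3-(triethylsilyloxy)germacra-1(10),4-dien-8-ol
Product: 18 (1(10)Z,3S,4Z,6S,7R,8S)-6-acetoxy-8-benzoyloxygermacra-1(10),4-dien-3-ol, via silyl ether benzoate 17 (not isolated)
Conditions: BzCl, DMAP, pyridine, 0 °C to rt; MeOH quench; then HF·pyridine, THF, 0 °C
Reagents that add atoms: benzoyl chloride, O=C(Cl)c1ccccc1
Why: DMAP-catalysed acylation of the hindered secondary alcohol followed by fluoride cleavage of the silyl ether, neither of which touches the two esters once the excess BzCl is quenched (esterification, desilylation).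

**Step 11**
Reactants: 18 (1(10)Z,3S,4Z,6S,7R,8S)-6-acetoxy-8-benzoyloxygermacra-1(10),4-dien-3-ol
Product: 19 (1(10)Z,3R,4Z,6S,7R,8S)-6-acetoxy-8-benzoyloxy-3-(chloroacetoxy)germacra-1(10),4-diene
Conditions: ClCH2CO2H, PPh3, DIAD, toluene, 0 °C to rt
Reagents that add atoms: chloroacetic acid, OC(=O)CCl
Why: Mitsunobu reaction, in which SN2 displacement of the oxyphosphonium by chloroacetate inverts C3 from S to R.

**Step 12**
Reactants: 19 (1(10)Z,3R,4Z,6S,7R,8S)-6-acetoxy-8-benzoyloxy-3-(chloroacetoxy)germacra-1(10),4-diene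
Product: 20 (1(10)Z,3R,4Z,6S,7R,8S)-6-acetoxy-8-benzoyloxygermacra-1(10),4-dien-3-ol
Conditions: thiourea, NaHCO3, EtOH, 50 °C
Reagents that add atoms: none
Why: Thiourea S-alkylation and cyclisation to pseudothiohydantoin removes the chloroacetyl group and leaves the acetate and benzoate untouched (chemoselective chloroacetate cleavage).

**Compound list**
1 | but-2-yn-1-ol | CC#CCO | starting material
2 | sodium 2,2-bis(2-methoxyethoxy)-3-methyl-2,5-dihydro-1,2-oxaluminol-2-uide (cyclic alkenylalanate) | [Na+].CC1=CCO[Al-]1(OCCOC)OCCOC | intermediate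
3 | (2Z)-3-iodobut-2-en-1-ol | C/C(I)=C/CO | intermediate
4 | triethyl{[(2Z)-3-iodobut-2-en-1-yl]oxy}silane | C/C(I)=C/CO[Si](CC)(CC)CC | intermediate
5 | 3-methylanisole | COc1cccc(C)c1 | starting material
6 | 1-methoxy-5-methylcyclohexa-1,4-diene | COC1=CCC=C(C)C1 | intermediate
7 | methyl (3Z)-6-hydroperoxy-6-methoxy-3-methylhex-3-enoate | COC(OO)C/C=C(/C)CC(=O)OC | intermediate
8 | methyl (3Z)-3-methyl-6-oxohex-3-enoate | O=CC/C=C(/C)CC(=O)OC | intermediate
9 | methyl (3Z,6S,7Z)-3,7-dimethyl-6,9-bis(triethylsilyloxy)nona-3,7-dienoate | CC[Si](CC)(CC)OC/C=C(/C)[C@@H](O[Si](CC)(CC)CC)C/C=C(/C)CC(=O)OC | intermediate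
10 | (3Z,6S,7Z)-N-methoxy-N,3,7-trimethyl-6,9-bis(triethylsilyloxy)nona-3,7-dienamide | CC[Si](CC)(CC)OC/C=C(/C)[C@@H](O[Si](CC)(CC)CC)C/C=C(/C)CC(=O)N(C)OC | intermediate
11 | (6Z,9S,10Z)-2,6,10-trimethyl-9,12-bis(triethylsilyloxy)dodeca-2,6,10-trien-4-one | CC[Si](CC)(CC)OC/C=C(/C)[C@@H](O[Si](CC)(CC)CC)C/C=C(/C)CC(=O)C=C(C)C | intermediate
12 | (3Z,6Z,9S,10Z)-2,6,10-trimethyl-4,9,12-tris(triethylsilyloxy)dodeca-3,6,10-triene | CC[Si](CC)(CC)OC/C=C(/C)[C@@H](O[Si](CC)(CC)CC)C/C=C(/C)C/C(O[Si](CC)(CC)CC)=C/C(C)C | intermediate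
13 | (6Z,9S,10Z)-3-bromo-2,6,10-trimethyl-9,12-bis(triethylsilyloxy)dodeca-6,10-dien-4-one (both C3 epimers) | CC[Si](CC)(CC)OC/C=C(/C)[C@@H](O[Si](CC)(CC)CC)C/C=C(/C)CC(=O)C(Br)C(C)C | intermediate
14 | (2Z,4S,6Z)-10-bromo-3,7,11-trimethyl-9-oxo-4-(triethylsilyloxy)dodeca-2,6-dienal | O=C/C=C(/C)[C@@H](O[Si](CC)(CC)CC)C/C=C(/C)CC(=O)C(Br)C(C)C | intermediate
15 | diiodosamarium aldolate of (1(10)Z,3S,4Z,6S,7S)-6-hydroxy-3-(triethylsilyloxy)germacra-1(10),4-dien-8-one | I[Sm](I)O[C@H]1/C=C(/C)[C@@H](O[Si](CC)(CC)CC)C/C=C(/C)CC(=O)[C@H]1C(C)C | intermediate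
16 | (1(10)Z,3S,4Z,6S,7R,8S)-6-acetoxy-3-(triethylsilyloxy)germacra-1(10),4-dien-8-ol | CC(=O)O[C@H]1/C=C(/C)[C@@H](O[Si](CC)(CC)CC)C/C=C(/C)C[C@H](O)[C@H]1C(C)C | intermediate
17 | (1(10)Z,3S,4Z,6S,7R,8S)-6-acetoxy-8-benzoyloxy-3-(triethylsilyloxy)germacra-1(10),4-diene | CC(=O)O[C@H]1/C=C(/C)[C@@H](O[Si](CC)(CC)CC)C/C=C(/C)C[C@H](OC(=O)c2ccccc2)[C@H]1C(C)C | intermediate
18 | (1(10)Z,3S,4Z,6S,7R,8S)-6-acetoxy-8-benzoyloxygermacra-1(10),4-dien-3-ol | CC(=O)O[C@H]1/C=C(/C)[C@@H](O)C/C=C(/C)C[C@H](OC(=O)c2ccccc2)[C@H]1C(C)C | intermediate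
19 | (1(10)Z,3R,4Z,6S,7R,8S)-6-acetoxy-8-benzoyloxy-3-(chloroacetoxy)germacra-1(10),4-diene | CC(=O)O[C@H]1/C=C(/C)[C@H](OC(=O)CCl)C/C=C(/C)C[C@H](OC(=O)c2ccccc2)[C@H]1C(C)C | intermediate
20 | (1(10)Z,3R,4Z,6S,7R,8S)-6-acetoxy-8-benzoyloxygermacra-1(10),4-dien-3-ol | CC(=O)O[C@H]1/C=C(/C)[C@H](O)C/C=C(/C)C[C@H](OC(=O)c2ccccc2)[C@H]1C(C)C | target

(The C7 descriptor of 15 is S only because the C8 ketone outranks C6; the geometry at C7 is the same as in 16 to 20.)

**Step count and risks**
Total: 12 steps. Longest linear sequence: 10 steps (steps 3 to 12, from 3-methylanisole); steps 1 and 2 are a two-step branch that joins at step 5.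

Steps most likely to fail:

Step 9. The ring closure competes with oligomerisation. The anti aldol geometry and the facial sense relative to C3 rest on transition-state models that could not be checked against a close precedent; either could come out the other way. The samarium aldolate may also undergo retro-aldol before the hydride shift. The fallback sets out from 14: CrCl2 and LiI in THF at high dilution (chromium Reformatsky; the trivalent chromium enolate adds irreversibly and only to aldehydes, usually anti) give the isolated hydroxy ketone (1(10)Z,3S,4Z,6S,7S)-6-hydroxy-3-(triethylsilyloxy)germacra-1(10),4-dien-8-one F1, whose configuration is proved before it is carried on. A separate Evans–Tishchenko reduction (SmI2 30 mol%, MeCHO, THF, −10 °C) then comes back to the route at 16.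

Step 5. Aldehyde 8 is a skipped, enolisable aldehyde that can isomerise or be silylated, and the enantioselectivity with a trisubstituted alkenyl iodide is not assured. The fallback sets out from 8 (with 4): iodine–lithium exchange on 4 (t-BuLi, Et2O, −78 °C), transmetallation with CeCl3 and addition to 8 at −78 °C give racemic methyl (3Z,7Z)-6-hydroxy-3,7-dimethyl-9-(triethylsilyloxy)nona-3,7-dienoate F2. Dess–Martin periodinane gives methyl (3Z,7Z)-3,7-dimethyl-6-oxo-9-(triethylsilyloxy)nona-3,7-dienoate F3. Reduction with (R)-2-methyl-CBS-oxazaborolidine and BH3·SMe2 gives methyl (3Z,6S,7Z)-6-hydroxy-3,7-dimethyl-9-(triethylsilyloxy)nona-3,7-dienoate F4. Et3SiCl and imidazole then come back to the route at 9.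

Step 8. The bromoketone must survive activated DMSO and amine base, and the Z-enal must not isomerise. The fallback sets out from 13: PPTS in MeOH–CH2Cl2 at 0 °C removes only the primary silyl group and gives (6Z,9S,10Z)-3-bromo-12-hydroxy-2,6,10-trimethyl-9-(triethylsilyloxy)dodeca-6,10-dien-4-one F5. MnO2 in CH2Cl2 oxidises the allylic alcohol under neutral conditions and comes back to the route at 14.

**Further compounds**
F1 | step 9 | (1(10)Z,3S,4Z,6S,7S)-6-hydroxy-3-(triethylsilyloxy)germacra-1(10),4-dien-8-one | O[C@H]1/C=C(/C)[C@@H](O[Si](CC)(CC)CC)C/C=C(/C)CC(=O)[C@H]1C(C)C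
F2 | step 5 | methyl (3Z,7Z)-6-hydroxy-3,7-dimethyl-9-(triethylsilyloxy)nona-3,7-dienoate (racemic) | CC[Si](CC)(CC)OC/C=C(/C)C(O)C/C=C(/C)CC(=O)OC
F3 | step 5 | methyl (3Z,7Z)-3,7-dimethyl-6-oxo-9-(triethylsilyloxy)nona-3,7-dienoate | CC[Si](CC)(CC)OC/C=C(/C)C(=O)C/C=C(/C)CC(=O)OC
F4 | step 5 | methyl (3Z,6S,7Z)-6-hydroxy-3,7-dimethyl-9-(triethylsilyloxy)nona-3,7-dienoate | CC[Si](CC)(CC)OC/C=C(/C)[C@@H](O)C/C=C(/C)CC(=O)OC
F5 | step 8 | (6Z,9S,10Z)-3-bromo-12-hydroxy-2,6,10-trimethyl-9-(triethylsilyloxy)dodeca-6,10-dien-4-one | OC/C=C(/C)[C@@H](O[Si](CC)(CC)CC)C/C=C(/C)CC(=O)C(Br)C(C)C
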